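Retrosynthesis: the target is cut, in one operation, back to two acyclic partners, a 3-chloro-2-oxobutyl ester that already carries the whole diester side chain and (2E)-4-methylpenta-2,4-dienal, through an amine-catalysed Michael addition followed by an intramolecular Darzens reaction.
Ring order inside that operation: cyclohexanone ring first (Michael C3–C4 bond, then aldol C1–C6 bond), oxirane second (C1–O bond, loss of chloride); all four stereocentres are set there.
Chloro keto ester ⇒ side-chain acid + 1,3-dichlorobutan-2-one (carboxylate alkylation at CH2Cl).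
Side-chain acid ⇒ allyl tiglate + methacrylic acid (cross-metathesis).
Dienal ⇒ methacrolein + formylmethylene phosphorane (Wittig olefination).

Assumption: allyl tiglate, 1,3-dichlorobutan-2-one and the (R)-diphenylprolinol silyl ether are taken as catalogue chemicals; core atoms are numbered as in the name of the target (C1 methyl-bearing, C2 carbonyl, C3 ester-bearing, C4 isopropenyl-bearing, C6 oxirane CH).

Step 1
Reactants: 1 prop-2-en-1-yl (2E)-2-methylbut-2-enoate (allyl tiglate); 2 2-methylprop-2-enoic acid (methacrylic acid)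
Product: 3 (2E)-2-methyl-4-{[(2E)-2-methylbut-2-enoyl]oxy}but-2-enoic acid
Conditions: 2 (5 equiv), second-generation Hoveyda–Grubbs catalyst RuCl2(H2IMes)(=CH-C6H4-2-OiPr) (5 mol %), CH2Cl2, 40 °C, N2 sweep
Reagents that add atoms: none
Why: Olefin cross-metathesis joins the terminal allyl alkene of 1 to the 1,1-disubstituted alkene of 2 (which does not homodimerise) with loss of ethene, the electron-poor trisubstituted tiglate alkene stays inert, and the new trisubstituted enoic acid forms as the thermodynamically preferred E isomer.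

Step 2
Reactants: 3 (2E)-2-methyl-4-{[(2E)-2-methylbut-2-enoyl]oxy}but-2-enoic acid; 4 1,3-dichlorobutan-2-one (racemic)
Product: 5 3-chloro-2-oxobutyl (2E)-2-methyl-4-{[(2E)-2-methylbut-2-enoyl]oxy}but-2-enoate (racemic at the CHCl carbon)
Conditions: 4 (1.5 equiv), KHCO3 (1.2 equiv), NaI (10 mol %), DMF, rt
Reagents that add atoms: none
Why: Iodide-assisted SN2 O-alkylation of the carboxylate by an α-chloro ketone, in which the primary CH2Cl of 4 reacts far faster than the secondary CHCl(Me), so the chloride needed for the later oxirane closure is kept; no stereocentre is controlled because the CHCl carbon is enolised later.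

Step 3
Reactants: 6 2-methylprop-2-enal (methacrolein); 7 2-(triphenyl-λ5-phosphanylidene)acetaldehyde
Product: 8 (2E)-4-methylpenta-2,4-dienal
Conditions: 6 (2 equiv), PhMe, 80 °C, sealed tube; filtered through silica and kept as a cold PhMe solution
Reagents that add atoms: none
Why: Wittig olefination by a formyl-stabilised ylide gives the E enal, and the excess of 6 suppresses a second homologation of the product.

Step 4
Reactants: 5 3-chloro-2-oxobutyl (2E)-2-methyl-4-{[(2E)-2-methylbut-2-enoyl]oxy}but-2-enoate; 8 (2E)-4-methylpenta-2,4-dienal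
Product: 11 (1S,3R,4R,6S)-1-methyl-2-oxo-4-(prop-1-en-2-yl)-7-oxabicyclo[4.1.0]heptan-3-yl (2E)-2-methyl-4-{[(2E)-2-methylbut-2-enoyl]oxy}but-2-enoate (CNP0251261.1), via Michael adduct keto-aldehyde 9 (not isolated), via chlorohydrin aldol 10 (not isolated)
Conditions: 8 (1.5 equiv), (R)-2-[diphenyl(trimethylsilyloxy)methyl]pyrrolidine (20 mol %), K2CO3 (0.5 equiv), PhMe, 0 °C to rt; then DMF, K2CO3 (1.5 equiv), rt
Reagents that add atoms: none
Why: Proposed new method: the amine turns 8 into an E-iminium ion whose CPh2(OSiMe3) group blocks one face, so the carbonate-generated enolate of 5 adds 1,4 through its unhindered CH(OCOR) carbon (bond formation at the CCl(Me) carbon would build a quaternary centre beside the branched β-carbon and cannot end in an oxirane) and the (R)-amine thereby fixes C4 as R, then the chloro ketone enolate of 9 closes the carbocycle in a reversible 6-(enolendo)-exo-trig aldol addition and only the chlorohydrin chair 10 that has the isopropenyl and acyloxy groups equatorial and O−/Cl trans-diaxial is emptied by intramolecular SN2 displacement (an intramolecular Darzens reaction), which puts the oxirane anti to the isopropenyl group (C1 S, C6 S), while the enolisable ester-bearing C3 settles in the trans-diequatorial R configuration under K2CO3; the closest known reaction type is the diarylprolinol silyl ether-catalysed Michael/aldol/SN2 domino of 4-chloro-3-oxobutanoate esters with enals, which gives epoxycyclohexanones in one pot.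

Compound list
1 | prop-2-en-1-yl (2E)-2-methylbut-2-enoate (allyl tiglate) | C=CCOC(=O)/C(C)=C/C | starting material
2 | 2-methylprop-2-enoic acid (methacrylic acid) | C=C(C)C(=O)O | starting material
3 | (2E)-2-methyl-4-{[(2E)-2-methylbut-2-enoyl]oxy}but-2-enoic acid | OC(=O)/C(C)=C/COC(=O)/C(C)=C/C | intermediate
4 | 1,3-dichlorobutan-2-one (racemic) | CC(Cl)C(=O)CCl | starting material
5 | 3-chloro-2-oxobutyl (2E)-2-methyl-4-{[(2E)-2-methylbut-2-enoyl]oxy}but-2-enoate (racemic at the CHCl carbon) | CC(Cl)C(=O)COC(=O)/C(C)=C/COC(=O)/C(C)=C/C | intermediate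
6 | 2-methylprop-2-enal (methacrolein) | C=C(C)C=O | starting material
7 | 2-(triphenyl-λ5-phosphanylidene)acetaldehyde | O=CC=P(c1ccccc1)(c1ccccc1)c1ccccc1 | starting material
8 | (2E)-4-methylpenta-2,4-dienal | C=C(C)/C=C/C=O | intermediate
9 | (3R,4R)-6-chloro-2-methyl-5-oxo-3-(2-oxoethyl)hept-1-en-4-yl (2E)-2-methyl-4-{[(2E)-2-methylbut-2-enoyl]oxy}but-2-enoate (both configurations at the CHCl carbon; not isolated) | C=C(C)[C@@H](CC=O)[C@@H](OC(=O)/C(C)=C/COC(=O)/C(C)=C/C)C(=O)C(C)Cl | intermediate
10 | (1R,3R,4S,6R)-3-chloro-4-hydroxy-3-methyl-2-oxo-6-(prop-1-en-2-yl)cyclohexyl (2E)-2-methyl-4-{[(2E)-2-methylbut-2-enoyl]oxy}but-2-enoate (formed as its alkoxide; not isolated) | C=C(C)[C@H]1C[C@H](O)[C@@](C)(Cl)C(=O)[C@@H]1OC(=O)/C(C)=C/COC(=O)/C(C)=C/C | intermediate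
11 | (1S,3R,4R,6S)-1-methyl-2-oxo-4-(prop-1-en-2-yl)-7-oxabicyclo[4.1.0]heptan-3-yl (2E)-2-methyl-4-{[(2E)-2-methylbut-2-enoyl]oxy}but-2-enoate (CNP0251261.1) | C=C(C)[C@H]1C[C@@H]2O[C@]2(C)C(=O)[C@@H]1OC(=O)/C(C)=C/COC(=O)/C(C)=C/C | target

Total step count: 4. Longest linear sequence: 3 steps (1, 2, 4).

Steps most likely to fail

Step 4 is the main risk. Ketone 5 is a much weaker carbon acid than the keto esters for which this domino is known, and its CCl(Me) carbon may compete. Dienal 8 may react 1,6 or polymerise, and the chloro ketone may alkylate the amine. The fallback sets out from 8 and comes back at 11, using 3 at the end. The donor is replaced by the doubly activated allyl 4-chloro-3-oxopentanoate F1, made by crossed Claisen condensation of allyl acetate with 2-chloropropanoyl chloride (LiN(SiMe3)2, THF, −78 °C). With 8, the same amine and then K2CO3/DMF, F1 undergoes the established Michael/aldol/oxirane-closure domino, again closing both rings in one flask, to give allyl (1S,3R,4S,6S)-1-methyl-2-oxo-4-(prop-1-en-2-yl)-7-oxabicyclo[4.1.0]heptane-3-carboxylate F2. Pd(PPh3)4 and morpholine in THF remove the allyl ester with loss of CO2 to give (1S,4S,6S)-1-methyl-4-(prop-1-en-2-yl)-7-oxabicyclo[4.1.0]heptan-2-one F3. Its lithium enolate (LiN(SiMe3)2, THF, −78 °C) is hydroxylated by 2-(phenylsulfonyl)-3-phenyloxaziridine anti to the neighbouring isopropenyl group to give (1S,3R,4R,6S)-3-hydroxy-1-methyl-4-(prop-1-en-2-yl)-7-oxabicyclo[4.1.0]heptan-2-one F4. Esterification of F4 with 3 (N,N'-dicyclohexylcarbodiimide, DMAP, CH2Cl2) gives 11.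

Step 1 is the second risk. Methacrylic acid is a sluggish cross-metathesis partner and the allyl ester can isomerise to a propenyl ester. The fallback sets out from 1 and comes back at 3, replacing metathesis by carbonyl olefination. The allyl alkene of 1 is cleaved (OsO4 2 mol %, NaIO4, 2,6-lutidine, dioxane/H2O) to 2-oxoethyl (2E)-2-methylbut-2-enoate F5. Wittig olefination with tert-butyl 2-(triphenyl-λ5-phosphanylidene)propanoate (CH2Cl2, rt) gives tert-butyl (2E)-2-methyl-4-{[(2E)-2-methylbut-2-enoyl]oxy}but-2-enoate F6, and CF3CO2H in CH2Cl2 frees 3.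

Step 3 is the third risk. Dienal 8 is volatile, polymerises easily and can be homologated a second time by the ylide. The fallback sets out from 6 and comes back at 8, building the diene at the ester oxidation level. Horner–Wadsworth–Emmons reaction of 6 with triethyl phosphonoacetate (NaH, THF, 0 °C) gives ethyl (2E)-4-methylpenta-2,4-dienoate F7. iBu2AlH (CH2Cl2, −78 °C) gives (2E)-4-methylpenta-2,4-dien-1-ol F8, and MnO2 (CH2Cl2, rt) gives 8 as a solution that is used at once.

Further compounds
F1 | step 4 | allyl 4-chloro-3-oxopentanoate (racemic) | CC(Cl)C(=O)CC(=O)OCC=C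
F2 | step 4 | allyl (1S,3R,4S,6S)-1-methyl-2-oxo-4-(prop-1-en-2-yl)-7-oxabicyclo[4.1.0]heptane-3-carboxylate | C=C(C)[C@H]1C[C@@H]2O[C@]2(C)C(=O)[C@@H]1C(=O)OCC=C
F3 | step 4 | (1S,4S,6S)-1-methyl-4-(prop-1-en-2-yl)-7-oxabicyclo[4.1.0]heptan-2-one | C=C(C)[C@H]1C[C@@H]2O[C@]2(C)C(=O)C1
F4 | step 4 | (1S,3R,4R,6S)-3-hydroxy-1-methyl-4-(prop-1-en-2-yl)-7-oxabicyclo[4.1.0]heptan-2-one | C=C(C)[C@H]1C[C@@H]2O[C@]2(C)C(=O)[C@@H]1O
F5 | step 1 | 2-oxoethyl (2E)-2-methylbut-2-enoate | O=CCOC(=O)/C(C)=C/C
F6 | step 1 | tert-butyl (2E)-2-methyl-4-{[(2E)-2-methylbut-2-enoyl]oxy}but-2-enoate | CC(C)(C)OC(=O)/C(C)=C/COC(=O)/C(C)=C/C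
F7 | step 3 | ethyl (2E)-4-methylpenta-2,4-dienoate | C=C(C)/C=C/C(=O)OCC
F8 | step 3 | (2E)-4-methylpenta-2,4-dien-1-ol | C=C(C)/C=C/CO
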